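**Plan**

- Retrosynthesis: the C3–OH bond is traced back to a C3–I bond, the O7–prenyl ether to a silyl-protected phenol, the O1–C2 bond of ring C to an aryl ynone whose ortho-methoxy group supplies O1, and the C3–C4 bond to an acetylide plus an aryl aldehyde.
- Enabling feature: C2 and C3 of ring C lie next to the C4 ketone and correspond to the two carbons of a conjugated alkyne, so one iodonium-triggered addition across that triple bond closes ring C through O1–C2 and leaves iodine on C3 as the seat of the later hydroxyl.
- Forward order: the silylated ring A aldehyde and the ring B alkyne are joined at C3–C4, the carbinol is oxidised to the ynone, ring C is closed with ICl, the 7-oxygen is desilylated and prenylated, and the C3 iodide is converted into the C3 hydroxyl last.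
- Stereochemistry: the target has no stereocentre and no stereogenic double bond; the only stereocentre on the way, the carbinol carbon of 5, is formed racemic and removed by oxidation.

Key step: step 4

Remark on the chemistry: the 7-oxygen is carried as a triisopropylsilyl ether. It has no alkene for ICl to attack, and fluoride can exchange it for prenyl while the C3 iodide is still present, so a 3-OH and a 7-OH never have to be told apart.

**Route**

Step 1
Reactants: 1 4-hydroxy-2-methoxybenzaldehyde
Product: 2 2-methoxy-4-[(triisopropylsilyl)oxy]benzaldehyde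
Conditions: TIPSCl (1.2 equiv), imidazole (2.5 equiv), DMF, rt
Reagents that add atoms: chlorotriisopropylsilane (TIPSCl), CC(C)[Si](Cl)(C(C)C)C(C)C
Why: Imidazole-promoted silylation of the acidic para-formyl phenol is a standard silyl ether formation, and the bulky triisopropylsilyl group should withstand the acetylide, MnO2 and ICl yet fall to fluoride.

Step 2
Reactants: 2 2-methoxy-4-[(triisopropylsilyl)oxy]benzaldehyde; 3 4-ethynyl-1,2-dimethoxybenzene
Product: 5 racemic 3-(3,4-dimethoxyphenyl)-1-{2-methoxy-4-[(triisopropylsilyl)oxy]phenyl}prop-2-yn-1-ol, via lithium (3,4-dimethoxyphenyl)acetylide 4 (not isolated)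
Conditions: 3, n-BuLi, THF, −78 °C; then 2, −78 to 0 °C; then H2O
Reagents that add atoms: none
Why: Deprotonation of the terminal alkyne and 1,2-addition of the lithium acetylide to the aryl aldehyde (alkynylation of an aldehyde) should form the C3–C4 bond, the new carbinol centre being racemic and erased in step 3.

Step 3
Reactants: 5 racemic 3-(3,4-dimethoxyphenyl)-1-{2-methoxy-4-[(triisopropylsilyl)oxy]phenyl}prop-2-yn-1-ol
Product: 6 3-(3,4-dimethoxyphenyl)-1-{2-methoxy-4-[(triisopropylsilyl)oxy]phenyl}prop-2-yn-1-one
Conditions: activated MnO2 (excess), CH2Cl2, rt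
Reagents that add atoms: none
Why: MnO2 oxidation of an alcohol that is both benzylic and propargylic is fast and should leave the silyl ether, the alkyne and the methyl ethers untouched.

Step 4
Reactants: 6 3-(3,4-dimethoxyphenyl)-1-{2-methoxy-4-[(triisopropylsilyl)oxy]phenyl}prop-2-yn-1-one
Product: 8 2-(3,4-dimethoxyphenyl)-3-iodo-7-[(triisopropylsilyl)oxy]-4H-chromen-4-one, via O-methyl chromenylium chloride 7 (not isolated)
Conditions: ICl (1.2 equiv, added slowly), CH2Cl2, −78 °C; then aq Na2S2O3
Reagents that add atoms: iodine monochloride, ClI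
Why: ICl delivers iodonium to the ynone triple bond, the ortho-methoxy oxygen of ring A attacks the aryl-bearing alkyne carbon anti to iodine to form O1–C2, and the resulting O-methyl oxonium 7 is dealkylated by chloride through SN2 at methyl, releasing MeCl and the neutral 3-iodochromone. The closest known reaction type is the ICl-induced demethylative iodocyclisation of 2-methoxyaryl alkynones to 3-iodochromones. Ring C closes in the 6-endo-dig mode. No stereocentre is created. The step needs six- over five-membered closure, which the substrate secures because the carbonyl polarises the alkyne and the electron-rich 3,4-dimethoxyphenyl group stabilises positive charge on the distal carbon, whereas the aurone-type 5-exo closure would need attack at the electron-poor carbon next to the carbonyl. It also needs alkyne activation to outrun iodination of the electron-rich arenes, which the low temperature and the small excess of ICl should ensure, and the silyl ether offers no alkene for ICl to add to.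

Step 5
Reactants: 8 2-(3,4-dimethoxyphenyl)-3-iodo-7-[(triisopropylsilyl)oxy]-4H-chromen-4-one; 9 prenyl bromide (1-bromo-3-methylbut-2-ene)
Product: 11 2-(3,4-dimethoxyphenyl)-3-iodo-7-[(3-methylbut-2-en-1-yl)oxy]-4H-chromen-4-one, via tetrabutylammonium chromen-7-olate 10 (not isolated)
Conditions: Bu4NF (1.1 equiv), THF, 0 °C; then 9 (1.5 equiv), 0 °C to rt
Reagents that add atoms: none
Why: Fluoride cleaves the aryl silyl ether to the ammonium phenoxide, which should undergo Williamson etherification (SN2) with the primary allylic bromide in the same flask, and since only one hydroxyl exists at this stage no site selectivity is required.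

Step 6
Reactants: 11 2-(3,4-dimethoxyphenyl)-3-iodo-7-[(3-methylbut-2-en-1-yl)oxy]-4H-chromen-4-one
Product: 14 2-(3,4-dimethoxyphenyl)-3-hydroxy-7-[(3-methylbut-2-en-1-yl)oxy]-4H-chromen-4-one, via chromen-3-ylmagnesium chloride 12 (not isolated), via dimethyl chromen-3-ylboronate 13 (not isolated)
Conditions: i-PrMgCl·LiCl (1.1 equiv), THF, −40 °C; B(OMe)3 (2 equiv), −40 to 0 °C; then 30% aq H2O2, aq NaHCO3, 0 °C to rt
Reagents that add atoms: hydrogen peroxide, OO
Why: Iodine–magnesium exchange on the electron-poor alkenyl iodide should outpace addition to the weakly electrophilic vinylogous-ester carbonyl, the 3-metallated flavone is the kind of species whose borate trapping and peroxide oxidation (boron-to-oxygen 1,2-shift) is an established way from flavones to flavonols, and the prenyl and methyl ethers are inert to all three reagents.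

**Compound list**

1 | 4-hydroxy-2-methoxybenzaldehyde | COc1cc(O)ccc1C=O | starting material
2 | 2-methoxy-4-[(triisopropylsilyl)oxy]benzaldehyde | COc1cc(O[Si](C(C)C)(C(C)C)C(C)C)ccc1C=O | intermediate
3 | 4-ethynyl-1,2-dimethoxybenzene | C#Cc1ccc(OC)c(OC)c1 | starting material
4 | lithium (3,4-dimethoxyphenyl)acetylide | [Li]C#Cc1ccc(OC)c(OC)c1 | intermediate (not isolated)
5 | racemic 3-(3,4-dimethoxyphenyl)-1-{2-methoxy-4-[(triisopropylsilyl)oxy]phenyl}prop-2-yn-1-ol | COc1cc(O[Si](C(C)C)(C(C)C)C(C)C)ccc1C(O)C#Cc1ccc(OC)c(OC)c1 | intermediate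
6 | 3-(3,4-dimethoxyphenyl)-1-{2-methoxy-4-[(triisopropylsilyl)oxy]phenyl}prop-2-yn-1-one | COc1cc(O[Si](C(C)C)(C(C)C)C(C)C)ccc1C(=O)C#Cc1ccc(OC)c(OC)c1 | intermediate
7 | 2-(3,4-dimethoxyphenyl)-3-iodo-1-methyl-4-oxo-7-[(triisopropylsilyl)oxy]-4H-chromen-1-ium chloride | COc1ccc(cc1OC)C1=C(I)C(=O)c2ccc(O[Si](C(C)C)(C(C)C)C(C)C)cc2[O+]1C.[Cl-] | intermediate (not isolated)
8 | 2-(3,4-dimethoxyphenyl)-3-iodo-7-[(triisopropylsilyl)oxy]-4H-chromen-4-one | COc1ccc(-c2oc3cc(O[Si](C(C)C)(C(C)C)C(C)C)ccc3c(=O)c2I)cc1OC | intermediate
9 | prenyl bromide (1-bromo-3-methylbut-2-ene) | CC(C)=CCBr | starting material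
10 | tetrabutylammonium 2-(3,4-dimethoxyphenyl)-3-iodo-4-oxo-4H-chromen-7-olate | COc1ccc(-c2oc3cc([O-])ccc3c(=O)c2I)cc1OC.CCCC[N+](CCCC)(CCCC)CCCC | intermediate (not isolated)
11 | 2-(3,4-dimethoxyphenyl)-3-iodo-7-[(3-methylbut-2-en-1-yl)oxy]-4H-chromen-4-one | COc1ccc(-c2oc3cc(OCC=C(C)C)ccc3c(=O)c2I)cc1OC | intermediate
12 | {2-(3,4-dimethoxyphenyl)-7-[(3-methylbut-2-en-1-yl)oxy]-4-oxo-4H-chromen-3-yl}magnesium chloride | COc1ccc(-c2oc3cc(OCC=C(C)C)ccc3c(=O)c2[Mg]Cl)cc1OC | intermediate (not isolated)
13 | dimethyl {2-(3,4-dimethoxyphenyl)-7-[(3-methylbut-2-en-1-yl)oxy]-4-oxo-4H-chromen-3-yl}boronate | COc1ccc(-c2oc3cc(OCC=C(C)C)ccc3c(=O)c2B(OC)OC)cc1OC | intermediate (not isolated)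
14 | 2-(3,4-dimethoxyphenyl)-3-hydroxy-7-[(3-methylbut-2-en-1-yl)oxy]-4H-chromen-4-one (CNP0167607.0) | COc1ccc(-c2oc3cc(OCC=C(C)C)ccc3c(=O)c2O)cc1OC | target

**Step count**

Total: 6 steps. Longest linear sequence: 6 steps (1 → 2 → 5 → 6 → 8 → 11 → 14); alkyne 3 and prenyl bromide 9 are bought.

**Steps most likely to fail**

Step 6. The organomagnesium intermediate may add to the C4 carbonyl or to C2 of another molecule, may open ring C by β-elimination of the phenoxide, or may be protonated before it meets the borate, which amounts to net deiodination. The fallback sets out from 11 and replaces the polar organometallic by catalytic C–B bond formation. Miyaura borylation (Pd(dppf)Cl2, B2pin2, KOAc, dioxane, 80 °C) should give the isolable pinacol boronate 2-(3,4-dimethoxyphenyl)-7-[(3-methylbut-2-en-1-yl)oxy]-3-(4,4,5,5-tetramethyl-1,3,2-dioxaborolan-2-yl)-4H-chromen-4-one F1. Oxidative addition of zerovalent palladium into the C–I bond should be much faster than ionisation of the hindered prenyl ether. Oxidation of F1 with NaBO3·4H2O in THF/H2O at rt returns to the route at 14.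

Step 4. Iodination of the electron-rich rings A or B, five-membered closure, plain addition of ICl across the triple bond without ring closure, or loss of the silyl group may compete. The fallback sets out from 6 and separates ring closure from iodination. BCl3 (CH2Cl2, −78 to 0 °C) removes the methyl group ortho to the chelating carbonyl to give the phenol 3-(3,4-dimethoxyphenyl)-1-{2-hydroxy-4-[(triisopropylsilyl)oxy]phenyl}prop-2-yn-1-one F2. Catalytic DMAP in DMF then effects the 6-endo-dig oxa-Michael closure to the flavone 2-(3,4-dimethoxyphenyl)-7-[(triisopropylsilyl)oxy]-4H-chromen-4-one F3. Deprotonation at C3 with LiN(i-Pr)2 (THF, −78 °C) followed by I2 places iodine regiospecifically at C3 and returns to the route at 8.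

Step 5. C-alkylation of the ambident phenoxide at C8 or C6, consumption of prenyl bromide by fluoride, or incomplete desilylation may lower the conversion. The fallback sets out from 8 and avoids a free phenoxide in the ether-forming event. Desilylation with Bu4NF buffered by AcOH (THF, 0 °C) and isolation gives the phenol 2-(3,4-dimethoxyphenyl)-7-hydroxy-3-iodo-4H-chromen-4-one F4. Mitsunobu etherification of F4 with 3-methylbut-2-en-1-ol (PPh3, DIAD, THF, 0 °C to rt) returns to the route at 11.

**Further compounds**

F1 | step 6 | 2-(3,4-dimethoxyphenyl)-7-[(3-methylbut-2-en-1-yl)oxy]-3-(4,4,5,5-tetramethyl-1,3,2-dioxaborolan-2-yl)-4H-chromen-4-one | COc1ccc(-c2oc3cc(OCC=C(C)C)ccc3c(=O)c2B4OC(C)(C)C(C)(C)O4)cc1OC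
F2 | step 4 | 3-(3,4-dimethoxyphenyl)-1-{2-hydroxy-4-[(triisopropylsilyl)oxy]phenyl}prop-2-yn-1-one | COc1ccc(C#CC(=O)c2ccc(O[Si](C(C)C)(C(C)C)C(C)C)cc2O)cc1OC
F3 | step 4 | 2-(3,4-dimethoxyphenyl)-7-[(triisopropylsilyl)oxy]-4H-chromen-4-one | COc1ccc(-c2cc(=O)c3ccc(O[Si](C(C)C)(C(C)C)C(C)C)cc3o2)cc1OC
F4 | step 5 | 2-(3,4-dimethoxyphenyl)-7-hydroxy-3-iodo-4H-chromen-4-one | COc1ccc(-c2oc3cc(O)ccc3c(=O)c2I)cc1OC
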